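The numbers in the tables come from a simulation for substances that don't exist, and the scatter is random.

I began with the easy step, which was to ask what the readings say with one process at work, and to let the others in afterwards.

all flasks: starting material 0.031 M

| flask | second substrate | capture agent | free catalyst | temperature | remark | time |
|---|---|---|---|---|---|---|
| theta | 0.031 M | 0.62 mM | 3.7 mM | 85 °C | run made earlier |  |
| alpha | 0.031 M | 0.62 mM | 9.4 mM | 100 °C | run made earlier |  |
| Saturday's | 0.0310 M | 0.620 mM | 4.6 mM | 100 °C |  | 50 h |
| Tuesday's | 0.0310 M | 0.620 mM | 20 mM | 100 °C |  | 50 h |

| run | time / h | target / % |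
|---|---|---|
| theta | 20.0 | 8.0 |
| theta | 40.0 | 13.6 |
| theta | 60.0 | 16.3 |
| theta | 96.0 | 21.3 |
| alpha | 4.00 | 14.2 |
| alpha | 12.0 | 28.8 |
| alpha | 25.0 | 38.3 |
| alpha | 40.0 | 37.1 |
| alpha | 48.0 | 36.4 |

(scatter of a reading: 0.5 percentage points)

* the winner by amount of target, in percent of the starting material charged; "neither" if no more than 2 percentage points parts them (Saturday's / Tuesday's / neither)
* how much target is there at the end, in percent of the starting material charged: Saturday's
* how much target is there at the end, in percent of the starting material charged: Tuesday's

- a species is counted by the starting material in it: one side product counts as two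
- steps thought possible: starting material + free catalyst <-> catalyst intermediate A; catalyst intermediate A -> free catalyst + target; second substrate + free catalyst <-> catalyst intermediate B; catalyst intermediate B -> free catalyst + second product; starting material + target -> side product; target <-> isomer of the product; catalyst intermediate A + capture agent -> trapped intermediate

With the main step alone, starting material passing through the catalyst to target, the first alpha reading was enough. Its 14.2% of the charge in 4.00 h gave, per catalyst charged, a read turnover frequency w of 0.117 h⁻¹ at 100 °C. The charge of starting material divided by w times the catalyst charged is the time the catalyst needs to pass that charge at its early rate. I called this the turnover clock, τ, and for Saturday's flask it was 57.6 h. For Tuesday's flask it was 13.2 h, and for alpha 28.2 h. So the main step alone turned over 86.8% of the charge in Saturday's flask by 50 h, and the whole charge in Tuesday's, whose clock ran out earlier.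

Next I let in the step of starting material with target. That step uses no catalyst, so target stops rising where its loss equals its making, and I took that level to go with the catalyst charged. The alpha peak, read as 38.3% at 25.0 h, near its clock, gave the scale. The number therefore fell to 18.7% for Saturday's flask and 81.5% for Tuesday's.

Last came the step from target to isomer. Alpha's readings went down to 36.4% at 48.0 h, so target was being lost in alpha. My own reckoning stayed at the scaled 18.7% for Saturday's flask, with no allowance for this step. Tuesday's flask has 36.8 h after its clock, and I put no figure on the loss of target there. I held only that, with more catalyst than alpha at the same temperature, it should stand near alpha's peak or above, and so should win.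

The forecast, a reckoning different from mine, named Tuesday's, with 22% (17% to 28%) for Saturday's flask and 50% (40% to 60%) for Tuesday's, holding that “more catalyst should give better selectivity”.

The flasks gave 26.4% for Saturday's and 40.9% for Tuesday's, so Tuesday's won.

    starting material + free catalyst ⇌ catalyst intermediate A (K = 35.0 L mol⁻¹, k = 180 L mol⁻¹ h⁻¹, Ea = 60.0 kJ mol⁻¹, ΔH = −36.0 kJ mol⁻¹)
    catalyst intermediate A → free catalyst + target (k = 0.350 h⁻¹, Ea = 109 kJ mol⁻¹)
    second substrate + free catalyst ⇌ catalyst intermediate B (K = 19.0 L mol⁻¹, k = 11.0 L mol⁻¹ h⁻¹, Ea = 88.0 kJ mol⁻¹, ΔH = −21.0 kJ mol⁻¹)
    catalyst intermediate B → free catalyst + second product (k = 0.300 h⁻¹, Ea = 125 kJ mol⁻¹)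
    starting material + target → side product (k = 1.50 L mol⁻¹ h⁻¹, Ea = 96.0 kJ mol⁻¹)
    target ⇌ isomer of the product (K = 1.20, k = 0.0330 h⁻¹, Ea = 127 kJ mol⁻¹, ΔH = −21.0 kJ mol⁻¹)
    catalyst intermediate A + capture agent → trapped intermediate (k = 6.50 L mol⁻¹ h⁻¹, Ea = 68.0 kJ mol⁻¹)
    (constants at 100 °C)

Saturday's flask at 50 h was short of its clock of 57.6 h and held 15.0% of its starting material, while Tuesday's was past its 13.2 h with 0.0659% left and target down from 50.9% at 25.0 h. In Saturday's flask the forward step from target to isomer alone has a half-life of 21 h, shorter than the time, and 19.9% stood as isomer. A flask like Saturday's kept at 85 °C has, from theta's first reading, a clock of 201 h, so 50 h is 24.9% of it, and that flask ended with 61.4% of its starting material left and target at 18.9%.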